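The numbers in the tables are simulated on assumed constants.

The charge is 0.27 M of starting complex, 0.486 M of incoming ligand and 0.0270 M of protic impurity. The set-ups differ in when these meet, and the asked share, a selectivity, turns on r, the rate of the second exchange, which we take as proportional to the stock of complex with one exchanged times the free incoming ligand.

| flask | starting complex | incoming ligand | protic impurity | remark | time |
|---|---|---|---|---|---|
| eta | 0.27 M | 0.486 M | 0.027 M | run made earlier |  |
| epsilon | 0.27 M | 0.33 M | 0.027 M | run made earlier |  |
| delta | 0.27 M | 0.73 M | 0.027 M | run made earlier |  |
| red | 0.27 M | 0.486 M (fed, over 12.0 d) | 0.0270 M | a stirred flask in which incoming ligand is dosed at a steady rate over 12.0 d without added volume, worked up at 15 d | 15 d |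
| teal | 0.27 M | 0.486 M | 0.0270 M | a closed flask charged with all of it at once and left for 15 d | 15 d |
| violet | 0.27 M | 0.486 M | 0.0270 M | one stirred flow tank at steady state, fed with the mixture as stated, mean residence time 15 d |  |
| amber | 0.27 M (fed, over 12.0 d) | 0.486 M | 0.0270 M | all but starting complex at the start; starting complex goes in evenly over 12.0 d, the run ends at 15 d | 15 d |

| run | time / d | complex with one exchanged / % | complex with two exchanged / % |
|---|---|---|---|
| eta | 1.04 | 41 | 7 |
| eta | 3.00 | 36 | 18 |
| eta | 5.00 | 26 | 24 |
| eta | 8.00 | 20 | 29 |
| eta | 12.0 | 15 | 37 |
| eta | 15.0 | 12 | 38 |
| epsilon | 3.00 | 31 | 8 |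
| epsilon | 6.00 | 25 | 16 |
| epsilon | 10.0 | 24 | 17 |
| epsilon | 12.0 | 18 | 24 |
| epsilon | 15.0 | 16 | 28 |
| epsilon | 20.0 | 12 | 29 |
| delta | 1.25 | 45 | 15 |
| delta | 4.00 | 27 | 36 |
| delta | 6.00 | 19 | 43 |
| delta | 10.0 | 17 | 50 |
| delta | 15.0 | 13 | 59 |
| delta | 20.0 | 10 | 65 |

(standard deviation of a reading: 2 percentage points)

1. the set-up with the highest share of complex with one exchanged in all that became complex with one exchanged or complex with two exchanged, at the outlet or at the end ("none" if the first two lie within 2 percentage points) (red / teal / violet / amber / none)
2. share of complex with one exchanged in all that became complex with one exchanged or complex with two exchanged, at the outlet or at the end, red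
3. share of complex with one exchanged in all that became complex with one exchanged or complex with two exchanged, at the outlet or at the end, teal
4. share of complex with one exchanged in all that became complex with one exchanged or complex with two exchanged, at the outlet or at the end, violet
5. share of complex with one exchanged in all that became complex with one exchanged or complex with two exchanged, at the outlet or at the end, amber

- the stated concentrations are those of everything mixed, before any reaction; amounts are the same in each set-up
- on the list of suspects stand: starting complex + incoming ligand <-> leaving ligand + complex with one exchanged; complex with one exchanged + incoming ligand <-> leaving ligand + complex with two exchanged; protic impurity + incoming ligand -> quenched reagent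
- the feed brings no volume worth counting
- the earlier runs were made in a closed, stirred flask

- Teal has eta's charge in eta's kind of flask, so eta's readings serve as teal's clock. In eta the two exchanged complexes total 48.0% at 1.04 d and 50.0% at 15.0 d, while complex with two exchanged gains 17 percentage points from 1.04 d to 5.00 d but 9 points from 8.00 d to 15.0 d. The slowing of r is therefore already in the readings, and they put teal's share near 24.0%.
- Red, a semi-batch flask, gets its ligand over 12.0 d. We measure r against r_full, the closed flask's rate just after the quick first exchange, neglecting the second exchange: eta's first reading gives a stock of 0.130 M beside 0.329 M free ligand, impurity deducted, and so an equilibrium ratio K of 0.363.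
- At mid-feed the same K splits the 0.216 M of ligand then past the impurity into 0.0905 M of stock and 0.126 M free, so we put r at a quarter of r_full.
- A rate going from zero through that quarter to r_full follows the square of the dose and averages a third of r_full, so in this estimate the 12.0 d of dosing do the work of 4.00 d, and the 3.00 d after it count whole.
- This gives the equivalent closed-flask time t_eq, the time a closed flask takes to do what the fed flask does: 7.00 d for red.
- Eta read between its readings at that time gives 22.0% with one exchanged and 27.3% with two, so we commit to about 44.6% for red, each reading carrying a scatter of 2 points. Violet's tank has no such clock, and we leave it unreckoned.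
- The forecast names red, with red 44%, teal 26%, violet 41% and amber 36%, and remarks: “Red leads violet only narrowly.”
- The flask gives red 44.4%, teal 25.7%, violet 39.8% and amber 35.0%, so the best is red.

    starting complex + incoming ligand ⇌ leaving ligand + complex with one exchanged (K = 0.390, k = 4.00 × 10⁻⁵ L mol⁻¹ s⁻¹)
    complex with one exchanged + incoming ligand ⇌ leaving ligand + complex with two exchanged (K = 19.0, k = 5.20 × 10⁻⁶ L mol⁻¹ s⁻¹)
    protic impurity + incoming ligand → quenched reagent (k = 0.00190 L mol⁻¹ s⁻¹)

- In red at 4.36 d, the forward first step alone gives starting complex a half-life of 2.6 d, shorter than the 24 d the forward second step alone gives incoming ligand. Red at 15 d holds 22.4% of complex with one exchanged and 28.0% of complex with two exchanged, and teal at 7.50 d, near t_eq of 7.00 d, holds 21.6% and 29.0%.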